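A small charge carries this flask: the incoming ligand dissolves from the gas towards 19 mM, far less than the 0.40 M of starting complex it has to work through.

starting complex 0.40 M; leaving ligand 2.00 M; gas 19 mM (held); time 40 min

* complex with one exchanged at 40 min, in percent of the starting complex charged
* the change that raises the amount of complex with one exchanged at 40 min, in percent of the starting complex charged most ("none" if none brings more than 2 percentage points) (noon / dusk / none)
* amount of complex with one exchanged at 40 min, in percent of the starting complex charged, after noon

- noon: doubling the transfer coefficient of step 4, all else as stated
- dusk: doubling the saturation concentration of gas, all else as stated

- where a step has two of a species, its rate is k times that concentration squared, and two are used at each turn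
- at the start none of incoming ligand is dissolved
- run time (flask): 40 min

    starting complex + incoming ligand ⇌ leaving ligand + complex with one exchanged (K1 = 2200, k1 = 0.0124 /M/s)
    complex with one exchanged + incoming ligand ⇌ leaving ligand + complex with two exchanged (K2 = 680, k2 = 0.00595 /M/s)
    complex with two exchanged + incoming ligand ⇌ leaving ligand + complex with three exchanged (K3 = 1460, k3 = 0.00685 /M/s)
    gas ⇌ incoming ligand, rate k4*(csat - [incoming ligand]) (k4 = 0.775 /s, csat = 19 mM)
    2 incoming ligand → homo dimer (k5 = 0.0840 /M/s)

First ask how much incoming ligand is dissolved. The first exchange and the dimer together draw about 0.155 mM/s at the start, and the gas feeds at its transfer coefficient 0.775 /s times the gap to saturation, so the gap need only be 0.200 mM. My level is therefore 18.8 mM, and because the gap is far smaller than saturation, I treat that level as constant, which makes each exchange pseudo-first-order. I also drop the ways back: with equal amounts of the two complexes, the first exchange balances at 0.909 mM of incoming ligand, far below my level. The starting complex then falls exponentially, and by my reckoning 57.1% of it remains after 40 min.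

Now divide the rate of change of the complex with one exchanged by the rate at which the starting complex falls. Level and time cancel, leaving the second exchange's rate constant over the first's, the selectivity factor 0.480. Call it s, and let m be the fraction of starting complex left. The share with one exchanged is then m to the power s, minus m, all divided by one minus s. For this flask I get 37.1%.

Noon halves the gap, giving a level of 18.9 mM, so m becomes 57.0% and the share 37.2%, a gain of 0.10 percentage points. Dusk, reckoned the same way, gives a level of 37.4 mM, so m becomes 32.8% and the share 49.5%, a gain of 12 points, more than the 2 points required, so I choose dusk.

The forecast gave 36.7% (from 35.5% to 38%), a little below my figure, with 36.8% after noon and dusk as the best change, on the ground that “Doubling the transfer coefficient therefore changes almost nothing”.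

The simulation gives 36.7%, and 36.9% after noon; the best change is dusk, with noon bringing 0.11 points and dusk 12 points.

Carry the selectivity factor over to the readings themselves. This flask still held 58% of its starting complex at 40.0 min, and 0.480 turns that reading into 36.5% with one exchanged, beside the simulated 36.7%. The neighbouring flask is the same flask read at 2.5 h, when 15% of the starting complex remains. The same formula gives 48.5% there, and that flask holds 46.9%.

(The constants used here are made up; the flask was simulated.)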